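The runs stem from a simulated flask for an exercise; noise was put on by code.

Monday's run, with 0.60 mM of free catalyst, is the one earlier run, and its first reading holds the number you need.

- Monday's: starting material 1.6 M; gas phase 75 mM (held); protic impurity 0.48 M; free catalyst 0.60 mM; run made earlier
- flask: starting material 1.6 M; gas phase 75 mM (held); protic impurity 0.480 M; free catalyst 1.2 mM; time 12 h

Monday's run (percent of the starting material charged)

| time / h | product / % | starting material / % |
|---|---|---|
| 0.417 | 25 | 51 |
| 1.33 | 47 | 23 |
| 2.50 | 53 | 19 |
| 4.00 | 54 | 15 |

(scatter of a reading: 2 percentage points)

- at the start none of the gas phase is in solution
- no earlier run changes the charge of free catalyst; that part of a forecast is a guess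

- the product standing at 12 h, as a percentage of the starting material charged
- concentration of dissolved gas in solution at 12 h, in percent of saturation

At 0.417 h Monday's run stood at 25% product and 51% starting material, so 24.0% had gone elsewhere. The protic impurity is my likely taker, since its charge is 30.0% of the starting material's. Suppose both paths are first order in starting material. It then cancels from their ratio, but that ratio can still hold the other concentrations, and those can change during a run. Your flask differs from Monday's run in its charge of free catalyst, so I take the product path as first order in free catalyst and treat the other concentrations as in Monday's run. I therefore carry the selectivity factor per catalyst, σ: product gained per unit of starting material lost to the other path, divided by the free catalyst charged. As a reading, with its scatter, σ is 1.74 mM⁻¹. No earlier run varies the catalyst, so this scaling is a guess.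

Now draw your flask, with 1.2 mM of free catalyst, twice Monday's. Its product should start steeper, reaching 25% by about 0.209 h. The ratio σC is 2.09, so product takes that many parts for each one lost, and my curve levels at 67.6%. Monday's run had stalled near 54% with 15% starting material unused, which looks like lost catalyst. Scaled to this charge, that capacity is 108%, more than this level, so I expect the knee to come from the starting material falling away.

The forecast, by its own route, gives 68% product and 99% of saturation, arguing that “doubling it roughly doubles the integrated activity”.

The flask gives 70.4% product and >99.9% of saturation.

    gas phase ⇌ dissolved gas, rate k1*(csat - [dissolved gas]) (kL = 4.90 min⁻¹)
    starting material + dissolved gas + free catalyst → free catalyst + product (k = 410 L² mol⁻² min⁻¹)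
    starting material + protic impurity → quenched substrate (k = 0.0530 L mol⁻¹ min⁻¹)
    dissolved gas + free catalyst → spent catalyst (k = 0.160 L mol⁻¹ min⁻¹)

The main reason for the shortfall is the turning of starting material into quenched substrate: without that step, this flask stands at 95.4% instead of 70.4%. Its final ratio of product to quenched substrate is 2.45, against the 2.09 reckoned from σ. For the neighbour flask with 0.0030 M of free catalyst, σ gives 83.9%, and that flask holds 80.9%.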